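Theta carries more free monomer than epsilon, at the same loading of initiator, and the meeting had to say which ends with the longer chains.

| setting | grey | blue | amber | theta | epsilon |
|---|---|---|---|---|---|
| free monomer | 0.036 M | 0.053 M | 0.088 M | 0.10 M | 0.030 M |
| transfer agent | 0.030 M | 0.030 M | 0.030 M | 0.0300 M | 0.0300 M |
| initiator | 2.5 mol% | 2.5 mol% | 2.5 mol% | 2.5 mol% | 2.5 mol% |
| remark | run made earlier | run made earlier | run made earlier |  |  |
| time |  |  |  | 8.0 min | 8.0 min |

| run | time / min | monomer in chains / % |
|---|---|---|
| grey | 0.667 | 0 |
| grey | 1.33 | 0.5 |
| grey | 3.00 | 2.3 |
| grey | 8.00 | 8.5 |
| blue | 2.00 | 2.3 |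
| blue | 4.00 | 6.3 |
| blue | 6.00 | 10.1 |
| blue | 8.00 | 13.2 |
| amber | 2.00 | 5.4 |
| amber | 4.00 | 13.2 |
| amber | 6.00 | 18.8 |
| amber | 8.00 | 23.6 |

(standard deviation of a reading: 0.3 percentage points)

- which of the two ends with the longer chains by the average number of monomer units in a chain (chains begun, living or dead) ("neither" if they lie within 10 %) (theta / epsilon / neither)
- average number of monomer units in a chain (chains begun, living or dead) at the end, theta
- average number of monomer units in a chain (chains begun, living or dead) at the end, epsilon

- the average divides the monomer in chains by the number of chains begun, living and dead together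
- on the list of suspects stand: free monomer + initiator -> living end + monomer in chains; free monomer + living end -> monomer in chains + living end; living end + transfer agent -> dead chain
- the earlier runs do not show the number of chains; that part of a forecast is a guess

I opened with both ends. Let x be the converted fraction and s the started share of the initiator, taking each started initiator as one chain, which the runs do not show. The length is then x/(loading × s). Late on, with s full, that is x/loading. Early on, I argued, a chain holds about one unit, so x/loading reads s itself: grey at 1.33 min gives 0.200, a rough figure, since the reading of 0.5 % carries a scatter of 0.3 percentage points.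

Joining the two, I treated the start as pseudo-first-order in initiator and took the start rate, the first-order rate at which initiator begins chains, 0.168 min⁻¹ in grey, scaled with c(free monomer). That puts s at 97.6 % for theta and 67.3 % for epsilon.

For x, I took the power of c(free monomer) between grey and amber at 8.00 min, 1.14, giving 27.3 % for theta and 6.90 % for epsilon. My lengths were therefore 11.2 and 4.10.

The forecaster answered with theta, 10.7 and 2.8, holding epsilon at “about 97% initiated”. We agreed on theta; my epsilon stood longer than the forecast's.

The flask gives 11.0 for theta and 3.80 for epsilon, so theta ends longer.

    free monomer + initiator → living end + monomer in chains (k = 0.0837 M⁻¹ s⁻¹)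
    free monomer + living end → monomer in chains + living end, rate k2*[living end]*[free monomer] (k = 0.537 M⁻¹ s⁻¹)
    living end + transfer agent → dead chain (kL = 0.101 M⁻¹ s⁻¹)

Epsilon is where the reckonings part: 31.1 % of its initiator is left at 8.00 min, so 68.9 % has started, against 97 % in the forecast and my 67.3 %. Theta read earlier, at 5.0 min, is the neighbour: the scaled start rate gives s = 90.3 %, and that flask has spent 89.9 % of its initiator. With 18.5 % in chains, the rule gives 8.19, and the flask stands at 8.23.

The data were computed from invented constants; scatter was added.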